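**Retrosynthetic overview**

- The methyl ester is traced back to a C3 acetaldehyde side chain (chlorite oxidation, then methylation), so the ring can be built on an enal.
- The only ring, the 3,6-dihydro-1,2-dioxine, is made in one flask by a formal [3+3] annulation that forms O2–C3 and C5–C6: a C6–O1–O2 unit (hydroperoxy orthoester 4) plus a C3–C4=C5 unit ((2E,4Z)-5-silyldienal 9).
- Enabling feature: C6 is a peroxy ketal carbon (it carries O1 and OMe) bonded directly to the cis C4=C5 alkene, so it is a latent peroxy(methoxy)carbenium ion that a Z-vinylsilane can capture. C3 lies β to the side-chain carbonyl, so O2 can be delivered by enantioselective conjugate addition.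
- Fragment 4 comes from heptadecanenitrile (Pinner orthoester, exchange with H2O2); fragment 9 from (E)-pent-2-en-4-yn-1-ol (C-silylation, Lindlar reduction, MnO2).

Key step: step 7

Remark: ring atoms are numbered O1, O2, C3 (bears CH2CO2Me), C4=C5, C6 (bears hexadecyl and OMe); the target is (3S,6S) with OMe and the C3 side chain cis, and the sense of induction of the (S)-catalyst in step 7 is taken from the usual face-shielding model of its iminium ions.

**Route**

Step 1
Reactants: 1 heptadecanenitrile
Product: 2 methyl heptadecanimidate hydrochloride
Conditions: HCl (g), MeOH (1.1 equiv), Et2O, 0 °C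
Reagents that add atoms: methanol, CO; hydrogen chloride, Cl
Why: Pinner reaction: protonation of the nitrile by HCl lets methanol add to give the imidate hydrochloride; no stereocentre is formed.

Step 2
Reactants: 2 methyl heptadecanimidate hydrochloride
Product: 3 1,1,1-trimethoxyheptadecane
Conditions: MeOH (excess), hexane, rt
Reagents that add atoms: methanol, CO
Why: Pinner orthoester synthesis: excess methanol adds twice to the imidate salt and ammonia leaves as insoluble NH4Cl, which drives the alcoholysis to the orthoester.

Step 3
Reactants: 3 1,1,1-trimethoxyheptadecane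
Product: 4 1-hydroperoxy-1,1-dimethoxyheptadecane
Conditions: anhydrous H2O2 (Et2O solution, 4 equiv), PPTS (2 mol %), 4 Å MS, Et2O, −20 °C; used at once as a cold solution
Reagents that add atoms: hydrogen peroxide, OO
Why: acid-catalysed alkoxy/hydroperoxy exchange at an orthoester carbon via the dimethoxycarbenium ion, the reaction type by which ketals and orthoesters are turned into perketals and peroxy orthoesters with hydroperoxides; excess H2O2, low temperature and sieves (uptake of MeOH) should hold it at mono-exchange.

Step 4
Reactants: 5 (E)-pent-2-en-4-yn-1-ol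
Product: 7 (E)-5-(trimethylsilyl)pent-2-en-4-yn-1-ol, via bis-silyl ether 6 (not isolated)
Conditions: EtMgBr (2.2 equiv), THF, 0 → 45 °C; TMSCl (2.2 equiv), 0 °C → rt; 1 M H2SO4 (aq) work-up
Reagents that add atoms: chlorotrimethylsilane, C[Si](C)(C)Cl
Why: C-silylation of a terminal alkyne through the magnesium alkoxide/acetylide dianion, both sites being silylated and only the labile O–Si bond being hydrolysed on acidic work-up.

Step 5
Reactants: 7 (E)-5-(trimethylsilyl)pent-2-en-4-yn-1-ol
Product: 8 (2E,4Z)-5-(trimethylsilyl)penta-2,4-dien-1-ol
Conditions: H2 (1 atm), Lindlar catalyst, quinoline, EtOAc, rt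
Reagents that add atoms: none
Why: Lindlar semi-hydrogenation: syn delivery of H2 to the silylalkyne on poisoned palladium should give the Z-vinylsilane and stop before the alkenes, which fixes the cis geometry of the later ring alkene.

Step 6
Reactants: 8 (2E,4Z)-5-(trimethylsilyl)penta-2,4-dien-1-ol
Product: 9 (2E,4Z)-5-(trimethylsilyl)penta-2,4-dienal
Conditions: activated MnO2, CH2Cl2, rt
Reagents that add atoms: none
Why: selective oxidation of an allylic alcohol with activated MnO2 under neutral heterogeneous conditions, which should leave the 2E and 4Z double bonds unchanged.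

Step 7
Reactants: 4 1-hydroperoxy-1,1-dimethoxyheptadecane; 9 (2E,4Z)-5-(trimethylsilyl)penta-2,4-dienal
Product: 11 2-[(3S,6S)-6-hexadecyl-6-methoxy-3,6-dihydro-1,2-dioxin-3-yl]acetaldehyde, via peroxy orthoester aldehyde 10 (not isolated)
Conditions: (S)-2-[diphenyl(trimethylsilyloxy)methyl]pyrrolidine (10 mol %), toluene, 0 °C; then CH2Cl2, −78 °C, TMSOTf (0.3 equiv), −78 → −40 °C; Et3N quench
Reagents that add atoms: none
Why: Proposed new method: the (S)-diarylprolinol silyl ether turns 9 into an E-iminium ion whose β-carbon (the future C3) should take the terminal oxygen of hydroperoxide 4 on the face opposite the diarylsiloxymethyl group, forming O2–C3 with S configuration by catalyst control, the closest known reaction type being the iminium-catalysed enantioselective conjugate peroxidation of enals with α-alkoxyalkyl hydroperoxides. TMSOTf then takes one methoxide from the peroxy orthoester of 10 and the peroxy(methoxy)carbenium ion is attacked by the silicon-bearing carbon of the Z-vinylsilane, forming C5–C6, after which the β-silyl cation loses Me3Si+ to the methoxide (MeOSiMe3, TMSOTf regenerated) so that the cis C4=C5 bond sits exactly where the vinylsilane was; the closest known reaction types are the vinylsilane-terminated cyclisation of oxocarbenium ions to 5,6-dihydro-2H-pyrans and Lewis acid C–C bond formation at peroxycarbenium ions made from peroxyketals. The dioxine ring closes in the 6-endo mode with respect to the vinylsilane. C6 is set by substrate control: in the chair-like transition state the C3 side chain is pseudo-equatorial and the carbenium ion reacts in its ester-like conformation with hexadecyl anti to the O–O tether, so hexadecyl becomes pseudo-equatorial and methoxy pseudo-axial (anomerically favoured), cis to the side chain, which is 6S. The step needs 1,4- and not 1,6-addition of the hydroperoxide (the δ-carbon carries the bulky silyl group), peroxidation and not epoxidation (low temperature, so that the enamine is protonated before it attacks the O–O bond), and ring closure before fragmentation of the peroxycarbenium ion (the β-silicon effect and the preset Z geometry should make the six-membered closure fast).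

Step 8
Reactants: 11 2-[(3S,6S)-6-hexadecyl-6-methoxy-3,6-dihydro-1,2-dioxin-3-yl]acetaldehyde
Product: 12 2-[(3S,6S)-6-hexadecyl-6-methoxy-3,6-dihydro-1,2-dioxin-3-yl]acetic acid
Conditions: NaClO2, NaH2PO4, 2-methylbut-2-ene, t-BuOH/H2O, 0 °C
Reagents that add atoms: sodium chlorite, [Na+].[O-]Cl=O
Why: Pinnick (chlorite) oxidation of the aldehyde to the acid with 2-methylbut-2-ene as HOCl scavenger; the buffered, cold conditions are not expected to touch the O–O bond, the ketal, the alkene or either stereocentre.

Step 9
Reactants: 12 2-[(3S,6S)-6-hexadecyl-6-methoxy-3,6-dihydro-1,2-dioxin-3-yl]acetic acid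
Product: 13 methyl 2-[(3S,6S)-6-hexadecyl-6-methoxy-3,6-dihydro-1,2-dioxin-3-yl]acetate (6-epi-chondrillin)
Conditions: TMSCHN2, MeOH/toluene, 0 °C
Reagents that add atoms: (trimethylsilyl)diazomethane, C[Si](C)(C)C=[N+]=[N-]
Why: esterification with (trimethylsilyl)diazomethane in methanol, a neutral methylation that should leave the peroxy ketal and both stereocentres unchanged.

**Compound list**

1 | heptadecanenitrile | CCCCCCCCCCCCCCCCC#N | starting material
2 | methyl heptadecanimidate hydrochloride | CCCCCCCCCCCCCCCCC(=[NH2+])OC.[Cl-] | intermediate
3 | 1,1,1-trimethoxyheptadecane | CCCCCCCCCCCCCCCCC(OC)(OC)OC | intermediate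
4 | 1-hydroperoxy-1,1-dimethoxyheptadecane | CCCCCCCCCCCCCCCCC(OC)(OC)OO | intermediate
5 | (E)-pent-2-en-4-yn-1-ol | OC/C=C/C#C | starting material
6 | (E)-trimethyl{[5-(trimethylsilyl)pent-2-en-4-yn-1-yl]oxy}silane | C[Si](C)(C)OC/C=C/C#C[Si](C)(C)C | intermediate
7 | (E)-5-(trimethylsilyl)pent-2-en-4-yn-1-ol | OC/C=C/C#C[Si](C)(C)C | intermediate
8 | (2E,4Z)-5-(trimethylsilyl)penta-2,4-dien-1-ol | OC/C=C/C=C\[Si](C)(C)C | intermediate
9 | (2E,4Z)-5-(trimethylsilyl)penta-2,4-dienal | O=C/C=C/C=C\[Si](C)(C)C | intermediate
10 | (3S,4Z)-3-[(1,1-dimethoxyheptadecyl)peroxy]-5-(trimethylsilyl)pent-4-enal | O=CC[C@H](OOC(OC)(OC)CCCCCCCCCCCCCCCC)/C=C\[Si](C)(C)C | intermediate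
11 | 2-[(3S,6S)-6-hexadecyl-6-methoxy-3,6-dihydro-1,2-dioxin-3-yl]acetaldehyde | CCCCCCCCCCCCCCCC[C@@]1(OC)C=C[C@H](CC=O)OO1 | intermediate
12 | 2-[(3S,6S)-6-hexadecyl-6-methoxy-3,6-dihydro-1,2-dioxin-3-yl]acetic acid | CCCCCCCCCCCCCCCC[C@@]1(OC)C=C[C@H](CC(=O)O)OO1 | intermediate
13 | methyl 2-[(3S,6S)-6-hexadecyl-6-methoxy-3,6-dihydro-1,2-dioxin-3-yl]acetate (6-epi-chondrillin) | CCCCCCCCCCCCCCCC[C@@]1(OC)C=C[C@H](CC(=O)OC)OO1 | target

**Step count and risks**

Total step count: 9. Longest linear sequence: 6 steps (steps 4–9 from 5; equally steps 1–3 and 7–9 from 1).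

Steps most likely to fail:

Step 7 (Proposed new method). In the first stage the enamine may close onto the O–O bond (epoxidation), or the acid-labile orthoester-level hydroperoxide may collapse before it adds. In the second stage the peroxycarbenium ion may fragment (loss of the C3 proton with O–O heterolysis), the aldehyde may be drawn into acetal formation, or facial selectivity at C6 may be poor. The fallback uses known reaction types only, puts the C5–C6 bond in place before the peroxide and closes the ring at C4=C5 by metathesis; it sets out from 3 and comes back to the route at 11. Vinylmagnesium bromide displaces one methoxy group of 3 to give 3,3-dimethoxynonadec-1-ene F1. Acid-catalysed exchange with H2O2 gives 3-hydroperoxy-3-methoxynonadec-1-ene F2. Iminium-catalysed conjugate peroxidation of commercial (2E,4E)-hexa-2,4-dienal with F2 and the same (S)-catalyst should give (3S,4E)-3-[(3-methoxynonadec-1-en-3-yl)peroxy]hex-4-enal F3 as both epimers at the ketal carbon. Ring-closing metathesis (second-generation ruthenium benzylidene catalyst, CH2Cl2, 40 °C) with loss of propene should then give 11 together with 2-[(3S,6R)-6-hexadecyl-6-methoxy-3,6-dihydro-1,2-dioxin-3-yl]acetaldehyde F4, which is removed by chromatography.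

Step 3. Exchange may run on to the bis(orthoester) peroxide or the dihydroperoxide, and traces of water with acid may collapse the product to methyl heptadecanoate. The fallback replaces the reversible exchange by an irreversible addition; it sets out from 3 and comes back at 4. Elimination of methanol from 3 (TMSOTf, i-Pr2NEt, CH2Cl2) gives the ketene acetal 1,1-dimethoxyheptadec-1-ene F5, and anhydrous H2O2 adds across the electron-rich double bond without added acid (Et2O, −40 °C) to give 4.

Step 8. The peroxy ketal may be hydrolysed to the hemiketal in the aqueous acidic medium, or the peroxide may be lost by β-elimination from the enolisable aldehyde while chlorite oxidation is still running. The fallback avoids water and the free acid; it sets out from 11 and comes back at 13. The aldehyde is oxidised directly to the methyl ester through its methyl hemiacetal with pyridinium dichromate in MeOH/DMF, so step 9 is skipped and no new compound is made.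

Further compounds
F1 | step 7 | 3,3-dimethoxynonadec-1-ene | C=CC(OC)(OC)CCCCCCCCCCCCCCCC
F2 | step 7 | 3-hydroperoxy-3-methoxynonadec-1-ene (racemic) | C=CC(OC)(OO)CCCCCCCCCCCCCCCC
F3 | step 7 | (3S,4E)-3-[(3-methoxynonadec-1-en-3-yl)peroxy]hex-4-enal (both epimers at the ketal carbon) | O=CC[C@H](OOC(OC)(C=C)CCCCCCCCCCCCCCCC)/C=C/C
F4 | step 7 | 2-[(3S,6R)-6-hexadecyl-6-methoxy-3,6-dihydro-1,2-dioxin-3-yl]acetaldehyde | CCCCCCCCCCCCCCCC[C@]1(OC)C=C[C@H](CC=O)OO1
F5 | step 3 | 1,1-dimethoxyheptadec-1-ene | CCCCCCCCCCCCCCCC=C(OC)OC
F0 | step 8 | none | none
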